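Late in a flask whose starting material is nearly gone, the question is no longer how fast it goes but where it went, so each molecule can be followed to one fork: it ends as target or it ends elsewhere.

| flask | starting material | first nucleophile | second nucleophile | temperature | remark | time |
|---|---|---|---|---|---|---|
| grey | 0.050 M | 2.5 equiv | 1.5 equiv | −10 °C | run made earlier |  |
| teal | 0.075 M | 2.5 equiv | 1.5 equiv | 12 °C | run made earlier |  |
| amber | 0.10 M | 5 equiv | 1.5 equiv | −10 °C | run made earlier |  |
| cedar | 0.10 M | 2.50 equiv | 1.50 equiv | −20 °C |  | 1.5 h |
| larch | 0.10 M | 2.50 equiv | 1.50 equiv | 0 °C |  | 1.5 h |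
| oak | 0.10 M | 2.50 equiv | 1.50 equiv | 20 °C |  | 1.5 h |

| run | time / min | target / % | starting material / % |
|---|---|---|---|
| grey | 4.00 | 4.2 | 82.3 |
| grey | 6.00 | 4.9 | 72.9 |
| grey | 12.0 | 8.4 | 53.6 |
| grey | 25.0 | 12.5 | 29.4 |
| grey | 50.0 | 16.9 | 9.9 |
| teal | 1.33 | 12.5 | 24.1 |
| teal | 2.00 | 16.6 | 12.6 |
| teal | 4.00 | 16.2 | 2.4 |
| teal | 8.00 | 16.6 | 0.4 |
| teal | 15.0 | 18.1 | 0 |
| amber | 10.0 | 17.2 | 61.1 |
| amber | 20.0 | 28.6 | 36.9 |
| amber | 25.0 | 29.2 | 29.1 |
| amber | 40.0 | 39.2 | 13.6 |
| amber | 50.0 | 43.4 | 7.1 |

(each reading ± 1 percentage point)

- a reading or a percentage of target counts all its forms, free or not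

- which flask leads in amount of target, in percent of the starting material charged ("all alike" within 1.5 percentage points) (cedar / larch / oak / all alike)
- how much target is there at the end, in percent of the starting material charged: cedar
- how much target is there at the end, in percent of the starting material charged: larch
- how much target is there at the end, in percent of the starting material charged: oak

At the last readings the grey run has made 16.9% of target with 9.9% of starting material left, the amber run 43.4% with 7.1% left, and the teal run 18.1% with 0% left. Dividing target by the other material consumed gives the odds at the fork, and dividing these by the charged c(first nucleophile) gives a selectivity factor, g: 1.85 M⁻¹ in the grey run, 1.75 M⁻¹ in the amber run and 1.18 M⁻¹ in the teal run. Grey and amber agree at one temperature, and the warmer teal run reads lower.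

Larch, at 0 °C with c(first nucleophile) of 0.250 M, lies between those temperatures. The grey half-life of 15.0 min is far shorter than 1.5 h, so even at that colder rate nearly all of the starting material is reckoned to be consumed in larch. If g falls steadily with warming, the grey g sets an upper estimate for larch's target at 31.6%, and the teal g a lower one at 22.8%, and these two make the bracket. Sliding ln g evenly with temperature tightens this to 1.51 M⁻¹, hence 27.4%. The same slide, applied to g and to the rate of loss of starting material, gives here 23.0% for cedar and 20.0% for oak.

The forecast names larch, with 21% for cedar, 26% for larch and 19.5% for oak, holding “so selectivity falls with warming”. Its larch figure lies inside the bracket, a little below the reckoning here.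

The flasks give 20.1% in cedar, 25.1% in larch and 17.5% in oak, and larch leads.

    intermediate → solvolysis product (k = 1.65 min⁻¹, Ea = 69.0 kJ mol⁻¹)
    starting material → intermediate (k = 0.0106 min⁻¹, Ea = 86.0 kJ mol⁻¹)
    second nucleophile ⇌ dormant form (K = 11.0, k = 0.0613 min⁻¹, Ea = 82.0 kJ mol⁻¹, ΔH = −29.0 kJ mol⁻¹)
    intermediate → side product (k = 0.344 min⁻¹, Ea = 78.0 kJ mol⁻¹)
    second nucleophile + intermediate → other capture product (k = 45.7 M⁻¹ min⁻¹, Ea = 36.0 kJ mol⁻¹)
    second nucleophile + target ⇌ idle adduct, settled at all times (K = 16.0 M⁻¹, ΔH = −37.0 kJ mol⁻¹)
    first nucleophile + intermediate → target (k = 6.88 M⁻¹ min⁻¹, Ea = 52.0 kJ mol⁻¹)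
    (constants at −20 °C)

Larch's target, inside the bracket, corresponds to g of 1.34 M⁻¹, between the teal 1.18 M⁻¹ and the grey 1.85 M⁻¹. In cedar the starting material has, by its step to the intermediate, a half-life of 1.1 h at 1.50 h, and 38.5% of it still stands there against 0% in larch, while cedar's target trails larch's with a g of 1.95 M⁻¹ that is higher. Cedar read later passes larch as read at 1.50 h: carried to 2.50 h, with 20.4% left, that g gives 26.1%, and cedar then holds 27.2%, above larch's 25.1%.

The data were computed for substances that don't exist; the scatter is artificial.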